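**Retrosynthetic overview**

1. The target is a hexasubstituted 2,6-dihydroxy-4-methoxybenzophenone. The last C–C bond made is the one from the phloroglucinol ring (ring A) to the carbonyl carbon. It is formed by lithiating the fully elaborated arene 14 and acylating it with the Weinreb amide of 3-hydroxybenzoic acid, used unprotected as its phenolate.
2. Enabling feature: the ring-A carbon that must carry the aroyl group is the only ring carbon still bearing hydrogen, and it lies between the two phenolic oxygens (O-2 and O-6 of the benzophenone). As MOM acetals these two oxygens jointly direct lithium to that C–H; once unmasked they are the chelating hydroxyls of the ketone.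
3. Arene 14: the ring A–CH2 bond comes from a Negishi coupling (aryl iodide 12 + alkylzinc 13). The E-alkenyl group comes from the aldehyde of 2,4,6-trihydroxybenzaldehyde (Wittig, then Z→E equilibration). Iodine is placed ortho to the one free, aldehyde-chelated OH, which is then methylated.
4. Side chain: the (R)-centre is taken from (R)-limonene oxide (glycol cleavage, Pinnick oxidation, Wittig methylenation, Barton iododecarboxylation) and is never touched.
5. Rings: none is formed. Both benzene rings are bought; the cyclohexane ring of limonene oxide is opened in step 1.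

Key step: step 12

Remark: commercial (+)-limonene oxide (cis/trans mixture, 4R) is used as such, because both epimers give the same keto-aldehyde.
Remark: the descriptor of the side-chain centre changes from R to S in 6 and 13 and back to R in 14 through CIP priorities only; its spatial arrangement is the same throughout.

**Step 1**
Reactants: 1 (4R)-limonene 1,2-oxide (cis/trans mixture)
Product: 2 (3R)-6-oxo-3-(prop-1-en-2-yl)heptanal
Conditions: H5IO6, THF/H2O, 0 °C → rt
Reagents that add atoms: water, O
Why: Periodic acid hydrolyses both epoxide diastereomers to the 1,2-diol and cleaves it (Malaprade glycol cleavage), so the mixture should converge on one keto-aldehyde, and the untouched (R)-centre carrying the isopropenyl group becomes the only stereocentre of the target.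

**Step 2**
Reactants: 2 (3R)-6-oxo-3-(prop-1-en-2-yl)heptanal
Product: 3 (3R)-6-oxo-3-(prop-1-en-2-yl)heptanoic acid
Conditions: NaClO2, NaH2PO4, 2-methyl-2-butene, t-BuOH/H2O, 0 °C → rt
Reagents that add atoms: sodium chlorite, [Na+].[O-]Cl=O
Why: Pinnick oxidation converts the aldehyde chemoselectively to the acid, with 2-methyl-2-butene scavenging HOCl so that the isopropenyl group and the β-stereocentre should stay intact.

**Step 3**
Reactants: 3 (3R)-6-oxo-3-(prop-1-en-2-yl)heptanoic acid
Product: 4 (3R)-6-methyl-3-(prop-1-en-2-yl)hept-6-enoic acid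
Conditions: Ph3PCH3Br (excess), KOt-Bu, THF, 0 °C → rt; aq. citric acid
Reagents that add atoms: methyltriphenylphosphonium bromide, C[P+](c1ccccc1)(c1ccccc1)c1ccccc1.[Br-]
Why: Wittig methylenation of the methyl ketone with excess ylide (the carboxylate is inert) installs the second 1,1-disubstituted alkene, and the stereocentre, β to the carboxylate and γ to the ketone, cannot epimerise.

**Step 4**
Reactants: 4 (3R)-6-methyl-3-(prop-1-en-2-yl)hept-6-enoic acid
Product: 6 (3S)-3-(iodomethyl)-2,6-dimethylhepta-1,6-diene, via Barton ester 5 (not isolated)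
Conditions: 1-hydroxypyridine-2(1H)-thione, DCC, DMAP (cat.), CH2Cl2, dark, 0 °C → rt; then CHI3, PhH, hν (tungsten lamp), 60 °C
Reagents that add atoms: iodoform, IC(I)I
Why: Barton decarboxylative iodination, in which the thiohydroxamate ester fragments to the primary alkyl radical and this abstracts iodine from iodoform faster than it can rearrange or add to an alkene, should excise the carboxyl carbon without touching the stereocentre.

**Step 5**
Reactants: 7 2,4,6-trihydroxybenzaldehyde
Product: 8 2-hydroxy-4,6-bis(methoxymethoxy)benzaldehyde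
Conditions: MOMCl (2 equiv), i-Pr2NEt, CH2Cl2, 0 °C → rt
Reagents that add atoms: chloromethyl methyl ether, COCCl
Why: O-alkylation (MOM acetal formation) takes the para hydroxyl and one ortho hydroxyl, while the remaining ortho OH is held in a hydrogen bond to the aldehyde and stays free, which singles out the oxygen that will become the methoxy group.

**Step 6**
Reactants: 8 2-hydroxy-4,6-bis(methoxymethoxy)benzaldehyde
Product: 9 2-hydroxy-3-iodo-4,6-bis(methoxymethoxy)benzaldehyde
Conditions: NIS (1 equiv), DMF, 0 °C → rt, dark
Reagents that add atoms: N-iodosuccinimide, O=C1CCC(=O)N1I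
Why: Electrophilic aromatic iodination is expected to occur ortho to the free chelated phenol (between OH and OMOM) in preference to the more crowded position between the two MOM ethers, which puts the halogen at the future side-chain carbon.

**Step 7**
Reactants: 9 2-hydroxy-3-iodo-4,6-bis(methoxymethoxy)benzaldehyde
Product: 10 3-iodo-2-methoxy-4,6-bis(methoxymethoxy)benzaldehyde
Conditions: MeI, K2CO3, DMF, rt → 40 °C
Reagents that add atoms: iodomethane, CI
Why: Williamson O-methylation of the phenoxide fixes the methoxy group between the aldehyde carbon and the iodide, exactly where the target has OMe between the alkenyl and the side-chain carbons.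

**Step 8**
Reactants: 10 3-iodo-2-methoxy-4,6-bis(methoxymethoxy)benzaldehyde
Product: 11 2-iodo-3-methoxy-1,5-bis(methoxymethoxy)-4-(3-methylbut-1-en-1-yl)benzene (Z/E mixture)
Conditions: i-BuPPh3Br, NaHMDS, THF, 0 °C; then 10, −78 °C → rt
Reagents that add atoms: isobutyltriphenylphosphonium bromide, CC(C)C[P+](c1ccccc1)(c1ccccc1)c1ccccc1.[Br-]
Why: Wittig olefination with the non-stabilised isobutyl ylide should build the 3-methylbut-1-enyl group as a Z/E mixture that need not be separated, the aryl iodide and the acetals being inert to the ylide.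

**Step 9**
Reactants: 11 2-iodo-3-methoxy-1,5-bis(methoxymethoxy)-4-(3-methylbut-1-en-1-yl)benzene (Z/E mixture)
Product: 12 2-iodo-3-methoxy-1,5-bis(methoxymethoxy)-4-[(1E)-3-methylbut-1-en-1-yl]benzene
Conditions: PhSSPh (cat.), THF, 400 nm LED, rt
Reagents that add atoms: none
Why: Thiyl-radical-catalysed alkene isomerisation (reversible PhS• addition and elimination, no positional shift) should funnel both isomers to the E-alkene, which is favoured because the Z-isomer clashes with the two ortho oxygens, and it is run before any 1,1-disubstituted alkene is in the molecule.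

**Step 10**
Reactants: 6 (3S)-3-(iodomethyl)-2,6-dimethylhepta-1,6-diene; 12 2-iodo-3-methoxy-1,5-bis(methoxymethoxy)-4-[(1E)-3-methylbut-1-en-1-yl]benzene
Product: 14 3-methoxy-1,5-bis(methoxymethoxy)-2-[(2R)-5-methyl-2-(prop-1-en-2-yl)hex-5-en-1-yl]-4-[(1E)-3-methylbut-1-en-1-yl]benzene, via alkylzinc iodide 13 (not isolated)
Conditions: 6, Zn dust (activated), LiCl, THF, 35 °C; then 12, Pd2(dba)3 (cat.), RuPhos (cat.), THF/NMP, 50 °C
Reagents that add atoms: none
Why: Negishi sp3–sp2 cross-coupling (zinc insertion into the primary iodide, then Pd/biarylphosphine coupling with the di-ortho-substituted aryl iodide) should join chain and arene, the stereocentre being β to zinc and carried over unchanged.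

**Step 11**
Reactants: 15 3-hydroxybenzoic acid
Product: 16 3-hydroxy-N-methoxy-N-methylbenzamide
Conditions: MeNH(OMe)·HCl, EDC·HCl, HOBt (cat.), N-methylmorpholine, CH2Cl2, 0 °C → rt
Reagents that add atoms: N,O-dimethylhydroxylamine hydrochloride, CNOC.Cl
Why: Carbodiimide amide coupling should give the Weinreb amide directly, the amine outcompeting the phenol for the activated ester.

**Step 12**
Reactants: 14 3-methoxy-1,5-bis(methoxymethoxy)-2-[(2R)-5-methyl-2-(prop-1-en-2-yl)hex-5-en-1-yl]-4-[(1E)-3-methylbut-1-en-1-yl]benzene; 16 3-hydroxy-N-methoxy-N-methylbenzamide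
Product: 19 {4-methoxy-2,6-bis(methoxymethoxy)-3-[(2R)-5-methyl-2-(prop-1-en-2-yl)hex-5-en-1-yl]-5-[(1E)-3-methylbut-1-en-1-yl]phenyl}(3-hydroxyphenyl)methanone, via aryllithium 17 (not isolated), via sodium phenolate 18 (not isolated)
Conditions: 14, n-BuLi (1.1 equiv), THF, −20 → 0 °C; separately 16, NaH, THF, 0 °C; combine at −78 °C → 0 °C; aq. NH4Cl
Reagents that add atoms: none
Why: n-BuLi is complexed by the two MOM acetal oxygens and removes the single ring hydrogen between them (cooperative directed ortho-metalation) to give aryllithium 17, which adds to the N-methoxy-N-methylamide of phenolate 18 to form a chelated tetrahedral adduct that releases ketone 19 only on aqueous work-up (Weinreb ketone synthesis). The closest known reaction type is lithiation of 1,3-bis(methoxymethoxy)arenes at C-2 followed by acylation, the usual entry to 2,6-dioxygenated benzophenones. No ring is closed and no stereocentre is created; the (R)-centre has no acidic hydrogen and the E-alkene is not involved. The step needs site selectivity (aryl C–H against benzylic, allylic and acetal C–H, and against carbolithiation of the styrene), which the two flanking O-directing groups secure kinetically, helped by the electron-rich, di-ortho-substituted styrene being a poor acceptor at or below 0 °C. It also needs single addition, secured by the N,O-chelate and by the two ortho substituents that shield the ketone; masking the partner's phenol as its sodium salt saves a protecting group and consumes no aryllithium. The union runs under strictly non-acidic conditions, so the isopropenyl groups next to oxygenated positions should survive.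

**Step 13**
Reactants: 19 {4-methoxy-2,6-bis(methoxymethoxy)-3-[(2R)-5-methyl-2-(prop-1-en-2-yl)hex-5-en-1-yl]-5-[(1E)-3-methylbut-1-en-1-yl]phenyl}(3-hydroxyphenyl)methanone
Product: 20 {2,6-dihydroxy-4-methoxy-3-[(2R)-5-methyl-2-(prop-1-en-2-yl)hex-5-en-1-yl]-5-[(1E)-3-methylbut-1-en-1-yl]phenyl}(3-hydroxyphenyl)methanone (CNP0208548.1)
Conditions: HCl (1.25 M in MeOH, few equiv), MeOH/THF, 0 °C → rt
Reagents that add atoms: none
Why: Acid-catalysed transacetalisation to methanol should remove the two MOM ethers ortho to the ketone (assisted by hydrogen bonding to the carbonyl) under conditions mild enough for the 1,1-disubstituted alkenes, and nothing else in the molecule changes.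

**Compound list**

1 | (4R)-limonene 1,2-oxide (commercial cis/trans mixture at C-1/C-2) | CC12OC1C[C@@H](CC2)C(C)=C | starting material
2 | (3R)-6-oxo-3-(prop-1-en-2-yl)heptanal | CC(=O)CC[C@H](CC=O)C(C)=C | intermediate
3 | (3R)-6-oxo-3-(prop-1-en-2-yl)heptanoic acid | CC(=O)CC[C@H](CC(=O)O)C(C)=C | intermediate
4 | (3R)-6-methyl-3-(prop-1-en-2-yl)hept-6-enoic acid | C=C(C)CC[C@H](CC(=O)O)C(C)=C | intermediate
5 | 2-thioxopyridin-1(2H)-yl (3R)-6-methyl-3-(prop-1-en-2-yl)hept-6-enoate (Barton ester, not isolated) | C=C(C)CC[C@H](CC(=O)ON1C=CC=CC1=S)C(C)=C | intermediate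
6 | (3S)-3-(iodomethyl)-2,6-dimethylhepta-1,6-diene | C=C(C)CC[C@H](CI)C(C)=C | intermediate
7 | 2,4,6-trihydroxybenzaldehyde | O=Cc1c(O)cc(O)cc1O | starting material
8 | 2-hydroxy-4,6-bis(methoxymethoxy)benzaldehyde | O=Cc1c(O)cc(OCOC)cc1OCOC | intermediate
9 | 2-hydroxy-3-iodo-4,6-bis(methoxymethoxy)benzaldehyde | O=Cc1c(O)c(I)c(OCOC)cc1OCOC | intermediate
10 | 3-iodo-2-methoxy-4,6-bis(methoxymethoxy)benzaldehyde | O=Cc1c(OC)c(I)c(OCOC)cc1OCOC | intermediate
11 | 2-iodo-3-methoxy-1,5-bis(methoxymethoxy)-4-(3-methylbut-1-en-1-yl)benzene (Z/E mixture) | CC(C)C=Cc1c(OC)c(I)c(OCOC)cc1OCOC | intermediate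
12 | 2-iodo-3-methoxy-1,5-bis(methoxymethoxy)-4-[(1E)-3-methylbut-1-en-1-yl]benzene | CC(C)/C=C/c1c(OC)c(I)c(OCOC)cc1OCOC | intermediate
13 | [(2S)-5-methyl-2-(prop-1-en-2-yl)hex-5-en-1-yl]zinc iodide (not isolated) | C=C(C)CC[C@H](C[Zn]I)C(C)=C | intermediate
14 | 3-methoxy-1,5-bis(methoxymethoxy)-2-[(2R)-5-methyl-2-(prop-1-en-2-yl)hex-5-en-1-yl]-4-[(1E)-3-methylbut-1-en-1-yl]benzene | C=C(C)CC[C@H](Cc1c(OC)c(/C=C/C(C)C)c(OCOC)cc1OCOC)C(C)=C | intermediate
15 | 3-hydroxybenzoic acid | O=C(O)c1cccc(O)c1 | starting material
16 | 3-hydroxy-N-methoxy-N-methylbenzamide | CON(C)C(=O)c1cccc(O)c1 | intermediate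
17 | {4-methoxy-2,6-bis(methoxymethoxy)-3-[(2R)-5-methyl-2-(prop-1-en-2-yl)hex-5-en-1-yl]-5-[(1E)-3-methylbut-1-en-1-yl]phenyl}lithium (not isolated) | C=C(C)CC[C@H](Cc1c(OC)c(/C=C/C(C)C)c(OCOC)c([Li])c1OCOC)C(C)=C | intermediate
18 | sodium 3-[methoxy(methyl)carbamoyl]phenolate (not isolated) | CON(C)C(=O)c1cccc([O-])c1.[Na+] | intermediate
19 | {4-methoxy-2,6-bis(methoxymethoxy)-3-[(2R)-5-methyl-2-(prop-1-en-2-yl)hex-5-en-1-yl]-5-[(1E)-3-methylbut-1-en-1-yl]phenyl}(3-hydroxyphenyl)methanone | C=C(C)CC[C@H](Cc1c(OC)c(/C=C/C(C)C)c(OCOC)c(C(=O)c2cccc(O)c2)c1OCOC)C(C)=C | intermediate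
20 | {2,6-dihydroxy-4-methoxy-3-[(2R)-5-methyl-2-(prop-1-en-2-yl)hex-5-en-1-yl]-5-[(1E)-3-methylbut-1-en-1-yl]phenyl}(3-hydroxyphenyl)methanone | C=C(C)CC[C@H](Cc1c(O)c(C(=O)c2cccc(O)c2)c(O)c(/C=C/C(C)C)c1OC)C(=C)C | target

**Totals**

Total step count: 13.
Longest linear sequence: 8 steps (5, 6, 7, 8, 9, 10, 12, 13, from 7 to 20).

**Three steps most likely to fail**

Step 12 (key step). The buttressed aryllithium may add only slowly to the amide of the aggregated phenolate and act as a base instead (proton transfer from the partner, or elimination at the N-methoxy group), returning 14. The fallback sets out from 14 and comes back at 19. Compound 14 is lithiated as in step 12 and the aryllithium 17 is added at −78 °C to commercial 3-[(tert-butyldimethylsilyl)oxy]benzaldehyde, the least hindered and most reactive acceptor, to give the silyl-protected diarylmethanol F1 as a mixture of carbinol epimers. Dess–Martin oxidation (NaHCO3, CH2Cl2) then gives the silyl-protected ketone F2, and TBAF in THF at 0 °C removes the silyl ether to give 19.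

Step 6. Iodination may also take place para to the free phenol (between the two MOM ethers) or twice, which would put the side chain on the wrong carbon. The fallback sets out from 8 and comes back at 12; it sets the regiochemistry by metalation instead of electrophilic substitution. Compound 8 is O-methylated (MeI, K2CO3, DMF) to the aldehyde F3. Wittig olefination as in step 8 gives the Z/E styrene F4, which is equilibrated as in step 9 to the E-styrene F5. n-BuLi in THF at 0 °C lithiates F5 between the two MOM ethers, and this site is capped in the flask with TMSCl. A second lithiation (s-BuLi, TMEDA, −78 °C) can then occur only between OMe and OMOM and is quenched with iodine to give the silylated iodide F6. Protodesilylation (wet TBAF in DMF, or KOTMS in wet DMSO) returns 12.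

Step 10. Zinc insertion may stall, or the β-branched alkylpalladium intermediate may undergo β-hydride elimination faster than reductive elimination at the crowded aryl centre, giving reduced arene and diene instead of 14. The fallback sets out from 12 and 4 and comes back at 14; it reverses the polarity and bypasses step 4. Compound 12 undergoes iodine–magnesium exchange (i-PrMgCl·LiCl, THF, 0 °C) and transmetalation with ZnCl2 to the arylzinc chloride F7. Acid 4 is converted with N-hydroxyphthalimide and DIC into the redox-active ester F8. A nickel-catalysed decarboxylative aryl–alkyl coupling of the Negishi type (NiCl2·glyme, 4,4'-di-tert-butyl-2,2'-bipyridine, THF/DMF, rt) then joins F7 and F8 to give 14.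

**Further compounds**

F1 | step 12 | {3-[(tert-butyldimethylsilyl)oxy]phenyl}{4-methoxy-2,6-bis(methoxymethoxy)-3-[(2R)-5-methyl-2-(prop-1-en-2-yl)hex-5-en-1-yl]-5-[(1E)-3-methylbut-1-en-1-yl]phenyl}methanol (both carbinol epimers) | C=C(C)CC[C@H](Cc1c(OC)c(/C=C/C(C)C)c(OCOC)c(C(O)c2cccc(O[Si](C)(C)C(C)(C)C)c2)c1OCOC)C(C)=C
F2 | step 12 | {3-[(tert-butyldimethylsilyl)oxy]phenyl}{4-methoxy-2,6-bis(methoxymethoxy)-3-[(2R)-5-methyl-2-(prop-1-en-2-yl)hex-5-en-1-yl]-5-[(1E)-3-methylbut-1-en-1-yl]phenyl}methanone | C=C(C)CC[C@H](Cc1c(OC)c(/C=C/C(C)C)c(OCOC)c(C(=O)c2cccc(O[Si](C)(C)C(C)(C)C)c2)c1OCOC)C(C)=C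
F3 | step 6 | 2-methoxy-4,6-bis(methoxymethoxy)benzaldehyde | O=Cc1c(OC)cc(OCOC)cc1OCOC
F4 | step 6 | 1-methoxy-3,5-bis(methoxymethoxy)-2-(3-methylbut-1-en-1-yl)benzene (Z/E mixture) | CC(C)C=Cc1c(OC)cc(OCOC)cc1OCOC
F5 | step 6 | 1-methoxy-3,5-bis(methoxymethoxy)-2-[(1E)-3-methylbut-1-en-1-yl]benzene | CC(C)/C=C/c1c(OC)cc(OCOC)cc1OCOC
F6 | step 6 | {3-iodo-4-methoxy-2,6-bis(methoxymethoxy)-5-[(1E)-3-methylbut-1-en-1-yl]phenyl}trimethylsilane | CC(C)/C=C/c1c(OC)c(I)c(OCOC)c([Si](C)(C)C)c1OCOC
F7 | step 10 | {2-methoxy-4,6-bis(methoxymethoxy)-3-[(1E)-3-methylbut-1-en-1-yl]phenyl}zinc chloride | CC(C)/C=C/c1c(OC)c([Zn]Cl)c(OCOC)cc1OCOC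
F8 | step 10 | 1,3-dioxoisoindolin-2-yl (3R)-6-methyl-3-(prop-1-en-2-yl)hept-6-enoate | C=C(C)CC[C@H](CC(=O)ON1C(=O)c2ccccc2C1=O)C(C)=C
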